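**Retrosynthetic overview**
- The only ring is the cyclohexene C1–C6. The strategy rests on its allylic secondary carbinol C4, which is bonded to alkene carbon C3 (of C2=C3) and to carbinol C5, so the ring is opened at the C3–C4 bond to an acyclic Z-alkenyl iodide (C3) and aldehyde (C4).
- That bond is formed in the penultimate step by an intramolecular Nozaki–Hiyama–Kishi addition (CrCl2, catalytic NiCl2), which closes the single ring and sets C4; global desilylation then gives the triol.
- The Z-iodoalkene comes from a C1 ethynyl group (iodination, then syn-hydroboration/protonolysis), and the aldehyde from a PMB-protected primary alcohol.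
- The C1 tertiary carbinol comes from chelation-controlled ethynylation of a β-hydroxy ketone, made by opening the PMB ether of (S)-glycidol (C4–C6, stereocentre C5) with a 2-alkyl-1,3-dithiane anion (C1 plus side chain).
- The (E)-heptadec-12-enyl chain comes from hex-1-yne and 11-bromoundecan-1-ol (acetylide alkylation, trans-reduction).

Key step: step 15

Remark: the ring numbering C1 (quaternary carbinol), C2=C3, C4 and C5 (secondary carbinols), C6 (CH2) is also used for the corresponding carbons of the acyclic intermediates; systematic names carry their own locants.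

**Route**

Step 1
Reactants: 1 hex-1-yne; 2 11-bromoundecan-1-ol
Product: 5 heptadec-12-yn-1-ol, via hex-1-ynyllithium 3 (not isolated), via lithium 11-bromoundecan-1-olate 4 (not isolated)
Conditions: n-BuLi (one equiv for 1, one for 2), THF–DMPU, −78 °C → rt
Reagents that add atoms: none
Why: SN2 alkylation of a lithium acetylide by a primary alkyl bromide (acetylide alkylation); the hydroxyl is carried as its lithium alkoxide and DMPU makes the acetylide reactive enough at room temperature.

Step 2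
Reactants: 5 heptadec-12-yn-1-ol
Product: 6 (E)-heptadec-12-en-1-ol
Conditions: Na, NH3(l)–THF, −33 °C
Reagents that add atoms: none
Why: Dissolving-metal reduction of an isolated internal alkyne gives the E-alkene through the more stable trans vinyl anion, and the isolated alkene formed is not reduced further.

Step 3
Reactants: 6 (E)-heptadec-12-en-1-ol
Product: 7 (E)-17-iodoheptadec-5-ene
Conditions: PPh3, I2, imidazole, CH2Cl2, 0 °C → rt
Reagents that add atoms: iodine (I2), II
Why: Appel-type iodination, in which iodide displaces the alkoxyphosphonium ion of the primary alcohol by SN2 without touching the alkene.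

Step 4
Reactants: 7 (E)-17-iodoheptadec-5-ene; 8 1,3-dithiane
Product: 10 2-[(E)-heptadec-12-en-1-yl]-1,3-dithiane, via 2-lithio-1,3-dithiane 9 (not isolated)
Conditions: n-BuLi, THF, −30 °C; then 7, −78 °C → rt
Reagents that add atoms: none
Why: Corey–Seebach alkylation, in which the sulfur-stabilised acyl-anion equivalent displaces a primary iodide cleanly.

Step 5
Reactants: 11 (S)-glycidol
Product: 13 (R)-2-{[(4-methoxybenzyl)oxy]methyl}oxirane, via sodium (S)-glycidolate 12 (not isolated)
Conditions: NaH, DMF, 0 °C; PMBCl, 0 °C → rt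
Reagents that add atoms: 4-methoxybenzyl chloride (PMBCl), COc1ccc(CCl)cc1
Why: Williamson etherification that leaves the stereocentre untouched (a Payne rearrangement of the glycidolate is degenerate and returns the same enantiomer); the descriptor changes from S to R only because the CIP priorities change.

Step 6
Reactants: 10 2-[(E)-heptadec-12-en-1-yl]-1,3-dithiane; 13 (R)-2-{[(4-methoxybenzyl)oxy]methyl}oxirane
Product: 15 (2R)-1-{2-[(E)-heptadec-12-en-1-yl]-1,3-dithian-2-yl}-3-[(4-methoxybenzyl)oxy]propan-2-ol, via 2-lithio-2-(heptadec-12-enyl)-1,3-dithiane 14 (not isolated)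
Conditions: t-BuLi, THF–HMPA (10:1), −78 °C; then 13, −78 → −20 °C
Reagents that add atoms: none
Why: Corey–Seebach dithiane anion opening of a terminal epoxide by SN2 at the unsubstituted carbon (C6), so the glycidol-derived carbinol centre C5 is carried over unchanged.

Step 7
Reactants: 15 (2R)-1-{2-[(E)-heptadec-12-en-1-yl]-1,3-dithian-2-yl}-3-[(4-methoxybenzyl)oxy]propan-2-ol
Product: 16 (2R,16E)-2-hydroxy-1-[(4-methoxybenzyl)oxy]henicos-16-en-4-one
Conditions: MeI, CaCO3, MeCN–H2O (9:1), 45 °C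
Reagents that add atoms: water, O
Why: Alkylative dithiane hydrolysis (S-methylation, then hydrolysis of the thionium ion) under near-neutral, non-oxidising conditions that spare the PMB ether, the chain alkene and the β-hydroxy ketone.

Step 8
Reactants: 16 (2R,16E)-2-hydroxy-1-[(4-methoxybenzyl)oxy]henicos-16-en-4-one
Product: 18 (2R,4R,16E)-4-ethynyl-1-[(4-methoxybenzyl)oxy]henicos-16-ene-2,4-diol, via bromomagnesium alkoxide chelate 17 (not isolated)
Conditions: HC≡CMgBr (4 equiv), CH2Cl2–THF, −78 → 0 °C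
Reagents that add atoms: ethynylmagnesium bromide, C#C[Mg]Br
Why: Chelation-controlled 1,3-induction in a Grignard addition to a β-hydroxy ketone: the first equivalent gives alkoxide 17, whose magnesium bridges the C5 oxygen and the C1 carbonyl in a six-membered half-chair with the CH2OPMB group equatorial, and the small ethynyl group adds axially, trans to that group, which sets C1 as R (C1–O and C5–O anti along the chain C2–C1–C6–C5).

Step 9
Reactants: 18 (2R,4R,16E)-4-ethynyl-1-[(4-methoxybenzyl)oxy]henicos-16-ene-2,4-diol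
Product: 19 (2R,4R,16E)-2-[(tert-butyldimethylsilyl)oxy]-4-ethynyl-1-[(4-methoxybenzyl)oxy]henicos-16-en-4-ol
Conditions: TBSCl, imidazole, DMF, 0 °C → rt
Reagents that add atoms: tert-butyldimethylsilyl chloride (TBSCl), CC(C)(C)[Si](C)(C)Cl
Why: Silylation with the silyl chloride and imidazole is selective on steric grounds for the secondary C5 hydroxyl over the tertiary C1 hydroxyl.

Step 10
Reactants: 19 (2R,4R,16E)-2-[(tert-butyldimethylsilyl)oxy]-4-ethynyl-1-[(4-methoxybenzyl)oxy]henicos-16-en-4-ol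
Product: 20 (2R,4R,16E)-2-[(tert-butyldimethylsilyl)oxy]-4-ethynyl-1-[(4-methoxybenzyl)oxy]-4-[(triethylsilyl)oxy]henicos-16-ene
Conditions: TESOTf, 2,6-lutidine, CH2Cl2, −78 → 0 °C
Reagents that add atoms: triethylsilyl trifluoromethanesulfonate (TESOTf), CC[Si](CC)(CC)OS(=O)(=O)C(F)(F)F
Why: The silyl triflate with a hindered base silylates the tertiary propargylic alcohol, which would otherwise form a five-membered lactol with the later C4 aldehyde.

Step 11
Reactants: 20 (2R,4R,16E)-2-[(tert-butyldimethylsilyl)oxy]-4-ethynyl-1-[(4-methoxybenzyl)oxy]-4-[(triethylsilyl)oxy]henicos-16-ene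
Product: 21 (2R,4R,16E)-2-[(tert-butyldimethylsilyl)oxy]-4-(iodoethynyl)-1-[(4-methoxybenzyl)oxy]-4-[(triethylsilyl)oxy]henicos-16-ene
Conditions: NIS, AgNO3 (10 mol %), acetone, rt, dark
Reagents that add atoms: N-iodosuccinimide (NIS), O=C1CCC(=O)N1I
Why: Silver-catalysed electrophilic iodination of a terminal alkyne through the silver acetylide, which is much faster than any reaction of the isolated alkene.

Step 12
Reactants: 21 (2R,4R,16E)-2-[(tert-butyldimethylsilyl)oxy]-4-(iodoethynyl)-1-[(4-methoxybenzyl)oxy]-4-[(triethylsilyl)oxy]henicos-16-ene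
Product: 23 (2R,4R,16E)-2-[(tert-butyldimethylsilyl)oxy]-4-[(Z)-2-iodoethenyl]-1-[(4-methoxybenzyl)oxy]-4-[(triethylsilyl)oxy]henicos-16-ene, via 1-iodoalkenylborane 22 (not isolated)
Conditions: Sia2BH (from BH3·THF, 2-methylbut-2-ene), THF, 0 °C; then AcOH, 0 °C → rt
Reagents that add atoms: none
Why: Hydroboration–protonolysis of a 1-iodoalkyne: syn addition of the hindered dialkylborane puts boron on the iodine-bearing carbon C3 and hydrogen on C2, and protonolysis of the C–B bond with retention gives the Z-iodoalkene, while the hindered borane reacts only very slowly with the trans-disubstituted chain alkene.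

Step 13
Reactants: 23 (2R,4R,16E)-2-[(tert-butyldimethylsilyl)oxy]-4-[(Z)-2-iodoethenyl]-1-[(4-methoxybenzyl)oxy]-4-[(triethylsilyl)oxy]henicos-16-ene
Product: 24 (2R,4R,16E)-2-[(tert-butyldimethylsilyl)oxy]-4-[(Z)-2-iodoethenyl]-4-[(triethylsilyl)oxy]henicos-16-en-1-ol
Conditions: DDQ, CH2Cl2–pH 7 buffer (10:1), 0 °C
Reagents that add atoms: none
Why: Oxidative PMB cleavage (hydride abstraction by DDQ, hydrolysis of the oxocarbenium ion) under buffered conditions that leave both silyl ethers, the alkenyl iodide and the isolated alkene intact.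

Step 14
Reactants: 24 (2R,4R,16E)-2-[(tert-butyldimethylsilyl)oxy]-4-[(Z)-2-iodoethenyl]-4-[(triethylsilyl)oxy]henicos-16-en-1-ol
Product: 25 (2R,4R,16E)-2-[(tert-butyldimethylsilyl)oxy]-4-[(Z)-2-iodoethenyl]-4-[(triethylsilyl)oxy]henicos-16-enal
Conditions: Dess–Martin periodinane, pyridine, CH2Cl2, 0 °C → rt
Reagents that add atoms: none
Why: Dess–Martin oxidation of the primary alcohol under buffered, non-epimerising conditions gives the α-silyloxy aldehyde, which is used directly.

Step 15
Reactants: 25 (2R,4R,16E)-2-[(tert-butyldimethylsilyl)oxy]-4-[(Z)-2-iodoethenyl]-4-[(triethylsilyl)oxy]henicos-16-enal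
Product: 27 (1R,4R,5R)-5-[(tert-butyldimethylsilyl)oxy]-1-[(E)-heptadec-12-en-1-yl]-1-[(triethylsilyl)oxy]cyclohex-2-en-4-ol, via alkenylchromium dichloride 26 (not isolated)
Conditions: CrCl2 (6 equiv), NiCl2 (2 mol %), degassed DMSO (0.005 M), rt
Reagents that add atoms: none
Why: CrCl2 reduces NiCl2 to zerovalent nickel, which inserts into the C3–I bond with retention of the Z geometry; transmetalation to trivalent chromium gives 26, whose C3 adds to the C4 aldehyde through a chromium-bridged four-centre transition state. The closest known reaction is the intramolecular Nozaki–Hiyama–Kishi coupling of an alkenyl iodide with an aldehyde, a standard carbocyclisation. The cyclohexene ring C1–C6 closes by a 6-exo-trig addition to the carbonyl, made easy because the Z-alkene already holds C1 and C3 cis. The new stereocentre C4 is controlled by the ring transition state: the chain on C1 and the OTBS group on C5 are cis-1,3 and both sit pseudo-equatorial in the chair-like closure (the other chair would make them 1,3-diaxial), and the chromium-bound carbonyl oxygen, held near the alkene plane by the Cr–C3 bond, takes the pseudo-equatorial site, which should give the 4,5-trans (4R) alcohol. The step needs this facial selectivity, retention of the alkene geometry and chemoselectivity for the aldehyde; the first rests on the C1 and C5 stereocentres, the others on the neutral conditions, which leave the silyl ethers, the chain alkene and the α-silyloxy centre untouched. High dilution keeps the coupling intramolecular.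

Step 16
Reactants: 27 (1R,4R,5R)-5-[(tert-butyldimethylsilyl)oxy]-1-[(E)-heptadec-12-en-1-yl]-1-[(triethylsilyl)oxy]cyclohex-2-en-4-ol
Product: 28 (1R,4R,5R)-1-[(E)-heptadec-12-en-1-yl]cyclohex-2-ene-1,4,5-triol
Conditions: TBAF (Bu4NF, 4 equiv), THF, 0 °C → rt
Reagents that add atoms: none
Why: Fluoride-driven cleavage of both silyl ethers (Si–F bond formation) under non-acidic conditions, which avoids ionisation of the tertiary allylic alcohol.

**Compound list**

1 | hex-1-yne | CCCCC#C | starting material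
2 | 11-bromoundecan-1-ol | OCCCCCCCCCCCBr | starting material
3 | hex-1-ynyllithium | CCCCC#C[Li] | intermediate (not isolated)
4 | lithium 11-bromoundecan-1-olate | [Li]OCCCCCCCCCCCBr | intermediate (not isolated)
5 | heptadec-12-yn-1-ol | CCCCC#CCCCCCCCCCCCO | intermediate
6 | (E)-heptadec-12-en-1-ol | CCCC/C=C/CCCCCCCCCCCO | intermediate
7 | (E)-17-iodoheptadec-5-ene | CCCC/C=C/CCCCCCCCCCCI | intermediate
8 | 1,3-dithiane | C1CSCSC1 | starting material
9 | 2-lithio-1,3-dithiane | [Li]C1SCCCS1 | intermediate (not isolated)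
10 | 2-[(E)-heptadec-12-en-1-yl]-1,3-dithiane | CCCC/C=C/CCCCCCCCCCCC1SCCCS1 | intermediate
11 | (S)-glycidol | OC[C@H]1CO1 | starting material
12 | sodium (S)-glycidolate | [Na]OC[C@H]1CO1 | intermediate (not isolated)
13 | (R)-2-{[(4-methoxybenzyl)oxy]methyl}oxirane (PMB ether of (S)-glycidol) | COc1ccc(COC[C@H]2CO2)cc1 | intermediate
14 | 2-lithio-2-[(E)-heptadec-12-en-1-yl]-1,3-dithiane | CCCC/C=C/CCCCCCCCCCCC1([Li])SCCCS1 | intermediate (not isolated)
15 | (2R)-1-{2-[(E)-heptadec-12-en-1-yl]-1,3-dithian-2-yl}-3-[(4-methoxybenzyl)oxy]propan-2-ol | CCCC/C=C/CCCCCCCCCCCC1(C[C@@H](O)COCc2ccc(OC)cc2)SCCCS1 | intermediate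
16 | (2R,16E)-2-hydroxy-1-[(4-methoxybenzyl)oxy]henicos-16-en-4-one | CCCC/C=C/CCCCCCCCCCCC(=O)C[C@@H](O)COCc1ccc(OC)cc1 | intermediate
17 | bromomagnesium alkoxide of 16 (six-membered Mg chelate with the ketone) | CCCC/C=C/CCCCCCCCCCCC(=O)C[C@@H](O[Mg]Br)COCc1ccc(OC)cc1 | intermediate (not isolated)
18 | (2R,4R,16E)-4-ethynyl-1-[(4-methoxybenzyl)oxy]henicos-16-ene-2,4-diol | CCCC/C=C/CCCCCCCCCCC[C@](O)(C#C)C[C@@H](O)COCc1ccc(OC)cc1 | intermediate
19 | (2R,4R,16E)-2-[(tert-butyldimethylsilyl)oxy]-4-ethynyl-1-[(4-methoxybenzyl)oxy]henicos-16-en-4-ol | CCCC/C=C/CCCCCCCCCCC[C@](O)(C#C)C[C@@H](O[Si](C)(C)C(C)(C)C)COCc1ccc(OC)cc1 | intermediate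
20 | (2R,4R,16E)-2-[(tert-butyldimethylsilyl)oxy]-4-ethynyl-1-[(4-methoxybenzyl)oxy]-4-[(triethylsilyl)oxy]henicos-16-ene | CCCC/C=C/CCCCCCCCCCC[C@](O[Si](CC)(CC)CC)(C#C)C[C@@H](O[Si](C)(C)C(C)(C)C)COCc1ccc(OC)cc1 | intermediate
21 | (2R,4R,16E)-2-[(tert-butyldimethylsilyl)oxy]-4-(iodoethynyl)-1-[(4-methoxybenzyl)oxy]-4-[(triethylsilyl)oxy]henicos-16-ene | CCCC/C=C/CCCCCCCCCCC[C@](O[Si](CC)(CC)CC)(C#CI)C[C@@H](O[Si](C)(C)C(C)(C)C)COCc1ccc(OC)cc1 | intermediate
22 | (Z)-1-iodoalkenyl-bis(3-methylbutan-2-yl)borane from 21 (boron and iodine on C3, C1 cis to iodine) | CCCC/C=C/CCCCCCCCCCC[C@](O[Si](CC)(CC)CC)(/C=C(\I)B(C(C)C(C)C)C(C)C(C)C)C[C@@H](O[Si](C)(C)C(C)(C)C)COCc1ccc(OC)cc1 | intermediate (not isolated)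
23 | (2R,4R,16E)-2-[(tert-butyldimethylsilyl)oxy]-4-[(Z)-2-iodoethenyl]-1-[(4-methoxybenzyl)oxy]-4-[(triethylsilyl)oxy]henicos-16-ene | CCCC/C=C/CCCCCCCCCCC[C@](O[Si](CC)(CC)CC)(/C=C\I)C[C@@H](O[Si](C)(C)C(C)(C)C)COCc1ccc(OC)cc1 | intermediate
24 | (2R,4R,16E)-2-[(tert-butyldimethylsilyl)oxy]-4-[(Z)-2-iodoethenyl]-4-[(triethylsilyl)oxy]henicos-16-en-1-ol | CCCC/C=C/CCCCCCCCCCC[C@](O[Si](CC)(CC)CC)(/C=C\I)C[C@@H](O[Si](C)(C)C(C)(C)C)CO | intermediate
25 | (2R,4R,16E)-2-[(tert-butyldimethylsilyl)oxy]-4-[(Z)-2-iodoethenyl]-4-[(triethylsilyl)oxy]henicos-16-enal | CCCC/C=C/CCCCCCCCCCC[C@](O[Si](CC)(CC)CC)(/C=C\I)C[C@@H](O[Si](C)(C)C(C)(C)C)C=O | intermediate (key-step precursor)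
26 | (Z)-alkenylchromium dichloride from 25 (trivalent chromium on C3) | CCCC/C=C/CCCCCCCCCCC[C@](O[Si](CC)(CC)CC)(/C=C\[Cr](Cl)Cl)C[C@@H](O[Si](C)(C)C(C)(C)C)C=O | intermediate (not isolated)
27 | (1R,4R,5R)-5-[(tert-butyldimethylsilyl)oxy]-1-[(E)-heptadec-12-en-1-yl]-1-[(triethylsilyl)oxy]cyclohex-2-en-4-ol (ring numbered from the quaternary carbon) | CCCC/C=C/CCCCCCCCCCC[C@]1(O[Si](CC)(CC)CC)C=C[C@@H](O)[C@H](O[Si](C)(C)C(C)(C)C)C1 | intermediate (key-step product)
28 | (1R,4R,5R)-1-[(E)-heptadec-12-en-1-yl]cyclohex-2-ene-1,4,5-triol (IUPAC locants: (1R,2R,4R)-4-[(12E)-heptadec-12-en-1-yl]cyclohex-5-ene-1,2,4-triol) | CCCC/C=C/CCCCCCCCCCC[C@]1(O)C=C[C@@H](O)[C@H](O)C1 | target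

**Step count**

Total step count: 16. Longest linear sequence: 15 steps (steps 1–4, then 6–16); step 5 is a one-step side branch.

**Steps most likely to fail**

1. Step 15 (ring closure). What may go wrong: the aldehyde is also attacked with its chromium-bound oxygen pseudo-axial (poor facial selectivity at C4), or the alkenyl metal is protonated before it cyclises. Fallback: it sets out from 25 and comes back at 27. The cyclisation is run as before, and the mixture of 27 and its C4 epimer (1R,4S,5R)-5-[(tert-butyldimethylsilyl)oxy]-1-[(E)-heptadec-12-en-1-yl]-1-[(triethylsilyl)oxy]cyclohex-2-en-4-ol F1 is oxidised without separation (Dess–Martin periodinane, pyridine, CH2Cl2) to the enone (4R,6R)-6-[(tert-butyldimethylsilyl)oxy]-4-[(E)-heptadec-12-en-1-yl]-4-[(triethylsilyl)oxy]cyclohex-2-en-1-one F2. Luche reduction (NaBH4, CeCl3·7H2O, MeOH, −78 °C) should then return 27: hydride adds along the axial trajectory to the locked half-chair (chain and OTBS pseudo-equatorial), on the face away from the pseudo-axial C1–OTES group, so the new hydroxyl ends pseudo-equatorial and trans to C5–OTBS. C4 is then set by a substrate-controlled 1,2-reduction of a cyclohexenone instead of by the C–C bond formation.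

2. Step 8 (ethynylation). What may go wrong: the magnesium chelate is not tight enough in the presence of THF, so both faces of the ketone are attacked (poor facial selectivity at C1), or the aldolate undergoes retro-aldol cleavage. Fallback: C1 is set by reagent control instead; the sequence sets out from 13 and 7 and comes back at 19.
   - Lithiated methyl propiolate (n-BuLi, THF, −78 °C) with BF3·OEt2 opens epoxide 13 to methyl (5R)-5-hydroxy-6-[(4-methoxybenzyl)oxy]hex-2-ynoate F3, and TBSCl/imidazole gives methyl (5R)-5-[(tert-butyldimethylsilyl)oxy]-6-[(4-methoxybenzyl)oxy]hex-2-ynoate F4.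
   - Iodide 7 with Mg in THF gives the Grignard reagent (E)-heptadec-12-en-1-ylmagnesium iodide F5. With CuBr·SMe2 (1 equiv, THF, −78 °C, protonation at −78 °C) it adds syn across the ynoate to give methyl (2Z,15E)-3-{(2R)-2-[(tert-butyldimethylsilyl)oxy]-3-[(4-methoxybenzyl)oxy]propyl}icosa-2,15-dienoate F6, with the new chain trans to the ester.
   - DIBAL-H (iBu2AlH, CH2Cl2, −78 °C) gives the allylic alcohol (2Z,15E)-3-{(2R)-2-[(tert-butyldimethylsilyl)oxy]-3-[(4-methoxybenzyl)oxy]propyl}icosa-2,15-dien-1-ol F7.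
   - Sharpless asymmetric epoxidation (Ti(OiPr)4, L-(+)-diethyl tartrate, t-BuOOH, 4 Å sieves, CH2Cl2, −20 °C) gives [(2S,3R)-3-{(2R)-2-[(tert-butyldimethylsilyl)oxy]-3-[(4-methoxybenzyl)oxy]propyl}-3-[(E)-heptadec-12-en-1-yl]oxiran-2-yl]methanol F8, which fixes the C1 configuration.
   - PPh3/CCl4 (NaHCO3, reflux) gives (2R,3R)-2-(chloromethyl)-3-{(2R)-2-[(tert-butyldimethylsilyl)oxy]-3-[(4-methoxybenzyl)oxy]propyl}-3-[(E)-heptadec-12-en-1-yl]oxirane F9.
   - LDA (LiN(iPr)2, 3.5 equiv, THF, −40 °C) effects the known base-induced double elimination of a 2,3-epoxy chloride (epoxide opening, then loss of HCl) to the tertiary propargylic alcohol 19, with the C1–O bond never broken.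

3. Step 12 (Z-iodoalkene). What may go wrong: the borane also adds to the chain alkene or adds twice to the alkyne, protonolysis is incomplete, or the Z geometry erodes. Fallback: it sets out from the terminal alkyne 20 and comes back at 23, bypassing the iodoalkyne 21. Radical anti-hydroindation with HInCl2 (from InCl3 and DIBAL-H (iBu2AlH), Et3B as initiator, THF, −78 °C) gives the (Z)-alkenylindium dichloride of 20 F10. It is iodinated in the same flask (I2, −78 → 0 °C) with retention to give 23. The indium radical adds only to the terminal alkyne, so the internal chain alkene should not be touched.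

**Further compounds**

F1 | step 15 | (1R,4S,5R)-5-[(tert-butyldimethylsilyl)oxy]-1-[(E)-heptadec-12-en-1-yl]-1-[(triethylsilyl)oxy]cyclohex-2-en-4-ol (C4 epimer of 27) | CCCC/C=C/CCCCCCCCCCC[C@]1(O[Si](CC)(CC)CC)C=C[C@H](O)[C@H](O[Si](C)(C)C(C)(C)C)C1
F2 | step 15 | (4R,6R)-6-[(tert-butyldimethylsilyl)oxy]-4-[(E)-heptadec-12-en-1-yl]-4-[(triethylsilyl)oxy]cyclohex-2-en-1-one | CCCC/C=C/CCCCCCCCCCC[C@]1(O[Si](CC)(CC)CC)C=CC(=O)[C@H](O[Si](C)(C)C(C)(C)C)C1
F3 | step 8 | methyl (5R)-5-hydroxy-6-[(4-methoxybenzyl)oxy]hex-2-ynoate | COC(=O)C#CC[C@@H](O)COCc1ccc(OC)cc1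
F4 | step 8 | methyl (5R)-5-[(tert-butyldimethylsilyl)oxy]-6-[(4-methoxybenzyl)oxy]hex-2-ynoate | COC(=O)C#CC[C@@H](O[Si](C)(C)C(C)(C)C)COCc1ccc(OC)cc1
F5 | step 8 | (E)-heptadec-12-en-1-ylmagnesium iodide | CCCC/C=C/CCCCCCCCCCC[Mg]I
F6 | step 8 | methyl (2Z,15E)-3-{(2R)-2-[(tert-butyldimethylsilyl)oxy]-3-[(4-methoxybenzyl)oxy]propyl}icosa-2,15-dienoate | COC(=O)/C=C(/CCCCCCCCCCC/C=C/CCCC)C[C@@H](O[Si](C)(C)C(C)(C)C)COCc1ccc(OC)cc1
F7 | step 8 | (2Z,15E)-3-{(2R)-2-[(tert-butyldimethylsilyl)oxy]-3-[(4-methoxybenzyl)oxy]propyl}icosa-2,15-dien-1-ol | OC/C=C(/CCCCCCCCCCC/C=C/CCCC)C[C@@H](O[Si](C)(C)C(C)(C)C)COCc1ccc(OC)cc1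
F8 | step 8 | [(2S,3R)-3-{(2R)-2-[(tert-butyldimethylsilyl)oxy]-3-[(4-methoxybenzyl)oxy]propyl}-3-[(E)-heptadec-12-en-1-yl]oxiran-2-yl]methanol | OC[C@@H]1O[C@]1(CCCCCCCCCCC/C=C/CCCC)C[C@@H](O[Si](C)(C)C(C)(C)C)COCc1ccc(OC)cc1
F9 | step 8 | (2R,3R)-2-(chloromethyl)-3-{(2R)-2-[(tert-butyldimethylsilyl)oxy]-3-[(4-methoxybenzyl)oxy]propyl}-3-[(E)-heptadec-12-en-1-yl]oxirane | ClC[C@@H]1O[C@]1(CCCCCCCCCCC/C=C/CCCC)C[C@@H](O[Si](C)(C)C(C)(C)C)COCc1ccc(OC)cc1
F10 | step 12 | (Z)-alkenylindium dichloride of 20 (indium on C3, cis to C1) | CCCC/C=C/CCCCCCCCCCC[C@](O[Si](CC)(CC)CC)(/C=C\[In](Cl)Cl)C[C@@H](O[Si](C)(C)C(C)(C)C)COCc1ccc(OC)cc1
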